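**Strategy.** The carbon skeleton is cut between C4′, the quaternary CH3/CH2OH-bearing carbon of the hexa-2,5-dienoic acid chain, and C5′, the methyl-bearing alkene carbon that hangs from C1 of the hexahydronaphthalenone. Because C4′ sits in a skipped 1,4-diene (C2′=C3′ and C5′=C6′), it is made by an SN2′ allyl–alkenyl coupling: a chiral NHC–copper catalyst transfers the Z-alkenyl group of a decalin alkenyl–B(pin) to the γ-carbon of an achiral E-allylic phosphate, creating the C4′–C5′ bond, the quaternary stereocentre and the vinyl precursor of the acrylic acid in one operation. The boronate precursor is a propynyl decalin built by desymmetrisation of a meso cyclohexanone and Robinson annulation.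

Key step: step 17

Remarks on the chemistry:
- Ring atoms carry naphthalenone locants (C1–C8a); side-chain atoms carry primed locants as in hexa-2,5-dienoic acid.
- Assumption 1: the (S,S)-amide in step 4 is assigned by analogy with 4-tert-butylcyclohexanone; if the enol ether of opposite sense forms, the (R,R)-amide is used.
- Assumption 2: in step 17 the enantiomer of the sulfonate NHC ligand that gives the (S)-configured quaternary carbon is taken; both enantiomers are available.
- Compounds 1, 6, 7, 12, 20, 21 and 27 are commercial.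

Step 1
Reactants: 1 2,6-dimethylbenzene-1,4-diol
Product: 2 all-cis-2,6-dimethylcyclohexane-1,4-diol (meso)
Conditions: H2 (60 bar), 5% Rh/Al2O3, iPrOH, 60 °C
Reagents that add atoms: none
Why: Heterogeneous arene hydrogenation over rhodium should add all hydrogens to one face, giving the all-cis meso diol in which one carbinol is flanked by both methyl groups.

Step 2
Reactants: 2 all-cis-2,6-dimethylcyclohexane-1,4-diol
Product: 3 (3R,5S)-4-hydroxy-3,5-dimethylcyclohexan-1-one (meso, OH cis to both methyls)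
Conditions: TEMPO (5 mol%), PhI(OAc)2 (1.05 equiv), CH2Cl2, 0 °C → rt
Reagents that add atoms: none
Why: The sterically demanding oxoammonium (TEMPO) oxidation should take the unhindered equatorial carbinol in preference to the axial one flanked by two methyl-bearing carbons; no stereocentre is touched.

Step 3
Reactants: 3 (3R,5S)-4-hydroxy-3,5-dimethylcyclohexan-1-one
Product: 4 (3R,5S)-4-[(tert-butyldimethylsilyl)oxy]-3,5-dimethylcyclohexan-1-one (meso)
Conditions: TBSOTf, 2,6-lutidine, CH2Cl2, −78 → 0 °C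
Reagents that add atoms: tert-butyldimethylsilyl trifluoromethanesulfonate, CC(C)(C)[Si](C)(C)OS(=O)(=O)C(F)(F)F
Why: Silyl triflate silylation of a hindered secondary alcohol; lutidine is too weak a base to enolise the ketone.

Step 4
Reactants: 4 (3R,5S)-4-[(tert-butyldimethylsilyl)oxy]-3,5-dimethylcyclohexan-1-one
Product: 5 (3R,4S,5S)-4-[(tert-butyldimethylsilyl)oxy]-3,5-dimethyl-1-[(trimethylsilyl)oxy]cyclohex-1-ene
Conditions: (S,S)-bis(1-phenylethyl)amine·HCl, n-BuLi (2 equiv), THF, −78 °C; TMSCl (in situ quench), −100 → −78 °C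
Reagents that add atoms: chlorotrimethylsilane, C[Si](C)(C)Cl
Why: Chiral lithium amide desymmetrisation of a meso ketone (Simpkins–Koga, LiCl-assisted): removal of one of the two enantiotopic axial α-protons places the enol double bond on one side, so the existing methyl and siloxy centres become those of a single enantiomer.

Step 5
Reactants: 6 but-2-ynal; 7 1-(triphenylphosphoranylidene)propan-2-one
Product: 8 (3E)-hept-3-en-5-yn-2-one
Conditions: CH2Cl2, 0 °C → rt
Reagents that add atoms: none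
Why: Wittig olefination with a stabilised acyl ylide, which should be E-selective.

Step 6
Reactants: 5 silyl enol ether; 8 (3E)-hept-3-en-5-yn-2-one
Product: 11 (4R,4aR,5R,6S,7S)-6-[(tert-butyldimethylsilyl)oxy]-5,7-dimethyl-4-(prop-1-yn-1-yl)-4,4a,5,6,7,8-hexahydronaphthalen-2(3H)-one, via lithium enolate 9 (not isolated), via 1,5-diketone 10 (not isolated)
Conditions: MeLi, THF, 0 °C; then 8, −78 → −40 °C; then NaOMe, MeOH, 0 °C → rt
Reagents that add atoms: none
Why: Kinetic Michael addition of the regiodefined lithium enolate followed by aldol condensation (Robinson annulation); C4a should be set by attack anti to the adjacent C5 methyl, and C4 by the chelated transition state of an E(O)-enolate with an E-enone, which gives the syn adduct (H4/H4a trans).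

Step 7
Reactants: 12 1-bromo-2,2-dimethoxypropane
Product: 13 3-bromo-2-methoxyprop-1-ene (2-methoxyallyl bromide)
Conditions: iPr2NEt·TsOH (cat.), 150 °C, MeOH distilled off
Reagents that add atoms: none
Why: Acid-catalysed thermal elimination of methanol from the ketal gives the enol ether, an acetonyl cation equivalent.

Step 8
Reactants: 11 bicyclic enone; 13 2-methoxyallyl bromide
Product: 14 (3R,4S,4aR,5R,6S,7S)-6-[(tert-butyldimethylsilyl)oxy]-3-(2-methoxyprop-2-en-1-yl)-5,7-dimethyl-4-(prop-1-yn-1-yl)-4,4a,5,6,7,8-hexahydronaphthalen-2(3H)-one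
Conditions: LDA, THF, −78 °C; 13, DMPU, −78 → −30 °C
Reagents that add atoms: none
Why: Kinetic α′-deprotonation of the enone gives the cross-conjugated dienolate, which should be alkylated at C3 anti to the C4 propynyl group (the C3 centre is planarised in step 9, so its configuration is inconsequential).

Step 9
Reactants: 14 alkylated enone
Product: 15 (4R,4aR,5R,6S,7S)-6-[(tert-butyldimethylsilyl)oxy]-3-(2-methoxyprop-2-en-1-yl)-5,7-dimethyl-4-(prop-1-yn-1-yl)-4,4a,5,6,7,8-hexahydronaphthalen-2-yl trifluoromethanesulfonate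
Conditions: KHMDS, THF, −78 °C; PhNTf2, −78 → 0 °C
Reagents that add atoms: N-phenylbis(trifluoromethanesulfonimide), O=S(=O)(N(c1ccccc1)S(=O)(=O)C(F)(F)F)C(F)(F)F
Why: A second kinetic α′-enolisation and O-triflation should give the cross-conjugated dienyl triflate, which fixes the position of the ring diene.

Step 10
Reactants: 15 dienyl triflate
Product: 16 tert-butyl{[(1R,2S,3S,8R,8aR)-7-(2-methoxyprop-2-en-1-yl)-1,3,6-trimethyl-8-(prop-1-yn-1-yl)-1,2,3,4,8,8a-hexahydronaphthalen-2-yl]oxy}dimethylsilane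
Conditions: MeMgBr, Fe(acac)3 (5 mol%), THF/NMP, −30 → 0 °C
Reagents that add atoms: methylmagnesium bromide, C[Mg]Br
Why: Iron-catalysed cross-coupling of an alkenyl triflate with a methyl Grignard reagent (Fürstner conditions); the silyl ether, enol ether and internal alkyne should be inert.

Step 11
Reactants: 16 silyl ether
Product: 17 (1R,2S,3S,8R,8aR)-7-(2-methoxyprop-2-en-1-yl)-1,3,6-trimethyl-8-(prop-1-yn-1-yl)-1,2,3,4,8,8a-hexahydronaphthalen-2-ol
Conditions: TBAF, THF, 50 °C
Reagents that add atoms: none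
Why: Fluoride cleavage of the silyl ether under non-acidic conditions keeps the acid-labile enol ether intact.

Step 12
Reactants: 17 secondary alcohol
Product: 18 (1R,3S,8R,8aR)-7-(2-methoxyprop-2-en-1-yl)-1,3,6-trimethyl-8-(prop-1-yn-1-yl)-3,4,8,8a-tetrahydronaphthalen-2(1H)-one
Conditions: Dess–Martin periodinane, NaHCO3, CH2Cl2, 0 °C → rt
Reagents that add atoms: none
Why: Dess–Martin oxidation of the hindered alcohol; both α-methyl groups are already equatorial, the thermodynamic arrangement, so later enolisation should not erode them.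

Step 13
Reactants: 18 propynyl ketone
Product: 19 (1R,3S,8S,8aR)-7-(2-methoxyprop-2-en-1-yl)-1,3,6-trimethyl-8-[(1Z)-2-(4,4,5,5-tetramethyl-1,3,2-dioxaborolan-2-yl)prop-1-en-1-yl]-3,4,8,8a-tetrahydronaphthalen-2(1H)-one
Conditions: B2pin2, CuCl (5 mol%), P(p-tol)3 (6 mol%), NaOtBu (10 mol%), MeOH (2 equiv), THF, rt
Reagents that add atoms: bis(pinacolato)diboron, CC1(C)OB(OC1(C)C)B1OC(C)(C)C(C)(C)O1
Why: Copper-catalysed syn-protoboration (borylcupration, then protonation) of the internal alkyne should place boron on the methyl-bearing alkyne carbon, away from the branched C8, giving the Z-alkenylboronate.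

Step 14
Reactants: 20 1-[(tert-butyldimethylsilyl)oxy]propan-2-one; 21 triethyl phosphonoacetate
Product: 22 ethyl (2E)-4-[(tert-butyldimethylsilyl)oxy]-3-methylbut-2-enoate
Conditions: NaH, THF, 0 °C → rt; Z-isomer removed by chromatography
Reagents that add atoms: none
Why: Horner–Wadsworth–Emmons olefination of the ketone, which should favour the E-enoate (ester trans to CH2OSi).

Step 15
Reactants: 22 E-enoate
Product: 23 (2E)-4-[(tert-butyldimethylsilyl)oxy]-3-methylbut-2-en-1-ol
Conditions: DIBAL-H (2.2 equiv), CH2Cl2, −78 °C; Rochelle salt work-up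
Reagents that add atoms: none
Why: DIBAL-H 1,2-reduction of the enoate to the allylic alcohol, with the alkene geometry retained.

Step 16
Reactants: 23 allylic alcohol
Product: 24 (2E)-4-[(tert-butyldimethylsilyl)oxy]-3-methylbut-2-en-1-yl diethyl phosphate
Conditions: ClP(O)(OEt)2, pyridine, DMAP (cat.), CH2Cl2, 0 °C
Reagents that add atoms: diethyl chlorophosphate, CCOP(=O)(Cl)OCC
Why: O-Phosphorylation of the primary allylic alcohol gives the electrophile for copper-catalysed allylic substitution.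

Step 17
Reactants: 19 Z-alkenylboronate; 24 E-allylic phosphate
Product: 25 (1R,3S,8S,8aR)-8-[(1E,3S)-3-({[tert-butyl(dimethyl)silyl]oxy}methyl)-2,3-dimethylpenta-1,4-dien-1-yl]-7-(2-methoxyprop-2-en-1-yl)-1,3,6-trimethyl-3,4,8,8a-tetrahydronaphthalen-2(1H)-one
Conditions: CuCl (5 mol%), chiral sulfonate-bearing imidazolinium salt (Hoveyda type, 5.5 mol%), NaOMe (1.5 equiv), THF, 22 → 40 °C
Reagents that add atoms: none
Why: NaOMe activates the alkenyl–B(pin) and transfers the alkenyl group, with retention of its geometry, to the chiral sulfonate NHC–copper complex, and the alkenylcopper then adds to the allylic phosphate in SN2′ fashion (attack at the γ-carbon anti to the phosphate, then reductive elimination from Cu(III)), forming the C4′–C5′ bond, the quaternary carbon and the vinyl group at once. The closest known reaction type is the NHC–Cu-catalysed enantioselective allylic substitution of E-trisubstituted allylic phosphates with alkenyl–B(pin) reagents, which is known to build all-carbon quaternary centres flanked by an alkenyl and a vinyl group. No ring is closed. The new quaternary stereocentre (S) should be set by the catalyst, whose sulfonate-bridged sodium ion binds the phosphate and presents one enantiotopic face of the γ-carbon (CH3 versus CH2OSi) to the Cu–alkenyl bond, while the ring stereocentres are too remote to bias it. The step needs γ- over α-selectivity, face selectivity and tolerance of the ring ketone; the first two are secured by the bidentate NHC–sulfonate–copper assembly and the E geometry of 24, the last by the low basicity of the boron-derived alkenylcopper. The enol ether keeps the base-sensitive β,γ-unsaturated methyl ketone masked under the NaOMe conditions.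

Step 18
Reactants: 25 coupled silyl ether
Product: 26 (1R,3S,8S,8aR)-8-[(1E,3S)-3-(hydroxymethyl)-2,3-dimethylpenta-1,4-dien-1-yl]-1,3,6-trimethyl-7-(2-oxopropyl)-3,4,8,8a-tetrahydronaphthalen-2(1H)-one
Conditions: aq. HF (48%), MeCN, 0 °C
Reagents that add atoms: water, O
Why: Mild acidic fluoride should hydrolyse the methyl enol ether to the methyl ketone and cleave the primary silyl ether in one operation, without the base that would move the β,γ-unsaturated ketone into conjugation.

Step 19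
Reactants: 26 vinyl diketo alcohol; 27 acrylic acid
Product: 28 (2E,4S,5E)-4-(hydroxymethyl)-4,5-dimethyl-6-[(1S,6S,8R,8aR)-3,6,8-trimethyl-7-oxo-2-(2-oxopropyl)-1,5,6,7,8,8a-hexahydronaphthalen-1-yl]hexa-2,5-dienoic acid
Conditions: Hoveyda–Grubbs II (10 mol%), acrylic acid (5 equiv), CH2Cl2, 40 °C
Reagents that add atoms: none
Why: Olefin cross-metathesis of the only monosubstituted alkene with an acrylate should give the E-enoic acid; the hindered vinyl group does not homodimerise, the tri- and tetrasubstituted alkenes are inert, and the neighbouring hydroxyl should assist.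

**Compound list**

1 | 2,6-dimethylbenzene-1,4-diol | Cc1cc(O)cc(C)c1O | starting material
2 | all-cis-2,6-dimethylcyclohexane-1,4-diol (meso) | O[C@@H]1C[C@H](C)[C@H](O)[C@H](C)C1 | intermediate
3 | (3R,5S)-4-hydroxy-3,5-dimethylcyclohexan-1-one (meso, OH cis to both methyls) | O=C1C[C@H](C)[C@H](O)[C@H](C)C1 | intermediate
4 | (3R,5S)-4-[(tert-butyldimethylsilyl)oxy]-3,5-dimethylcyclohexan-1-one (meso) | O=C1C[C@H](C)[C@H](O[Si](C)(C)C(C)(C)C)[C@H](C)C1 | intermediate
5 | (3R,4S,5S)-4-[(tert-butyldimethylsilyl)oxy]-3,5-dimethyl-1-[(trimethylsilyl)oxy]cyclohex-1-ene | C[Si](C)(C)OC1=C[C@@H](C)[C@@H](O[Si](C)(C)C(C)(C)C)[C@@H](C)C1 | intermediate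
6 | but-2-ynal | CC#CC=O | starting material
7 | 1-(triphenylphosphoranylidene)propan-2-one | CC(=O)C=P(c1ccccc1)(c1ccccc1)c1ccccc1 | starting material
8 | (3E)-hept-3-en-5-yn-2-one | CC#C/C=C/C(C)=O | intermediate
9 | lithium (3R,4S,5S)-4-[(tert-butyldimethylsilyl)oxy]-3,5-dimethylcyclohex-1-en-1-olate | [Li]OC1=C[C@@H](C)[C@@H](O[Si](C)(C)C(C)(C)C)[C@@H](C)C1 | intermediate
10 | (2R,3R,4S,5S)-4-[(tert-butyldimethylsilyl)oxy]-3,5-dimethyl-2-[(4R)-6-oxohept-2-yn-4-yl]cyclohexan-1-one | CC(=O)C[C@@H](C#CC)[C@@H]1[C@@H](C)[C@@H](O[Si](C)(C)C(C)(C)C)[C@@H](C)CC1=O | intermediate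
11 | (4R,4aR,5R,6S,7S)-6-[(tert-butyldimethylsilyl)oxy]-5,7-dimethyl-4-(prop-1-yn-1-yl)-4,4a,5,6,7,8-hexahydronaphthalen-2(3H)-one | O=C1C=C2C[C@H](C)[C@H](O[Si](C)(C)C(C)(C)C)[C@H](C)[C@H]2[C@H](C#CC)C1 | intermediate
12 | 1-bromo-2,2-dimethoxypropane | COC(C)(CBr)OC | starting material
13 | 3-bromo-2-methoxyprop-1-ene | C=C(OC)CBr | intermediate
14 | (3R,4S,4aR,5R,6S,7S)-6-[(tert-butyldimethylsilyl)oxy]-3-(2-methoxyprop-2-en-1-yl)-5,7-dimethyl-4-(prop-1-yn-1-yl)-4,4a,5,6,7,8-hexahydronaphthalen-2(3H)-one | O=C1C=C2C[C@H](C)[C@H](O[Si](C)(C)C(C)(C)C)[C@H](C)[C@H]2[C@H](C#CC)[C@H]1CC(OC)=C | intermediate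
15 | (4R,4aR,5R,6S,7S)-6-[(tert-butyldimethylsilyl)oxy]-3-(2-methoxyprop-2-en-1-yl)-5,7-dimethyl-4-(prop-1-yn-1-yl)-4,4a,5,6,7,8-hexahydronaphthalen-2-yl trifluoromethanesulfonate | C=C(OC)CC1=C(OS(=O)(=O)C(F)(F)F)C=C2C[C@H](C)[C@H](O[Si](C)(C)C(C)(C)C)[C@H](C)[C@H]2[C@@H]1C#CC | intermediate
16 | tert-butyl{[(1R,2S,3S,8R,8aR)-7-(2-methoxyprop-2-en-1-yl)-1,3,6-trimethyl-8-(prop-1-yn-1-yl)-1,2,3,4,8,8a-hexahydronaphthalen-2-yl]oxy}dimethylsilane | C=C(OC)CC1=C(C)C=C2C[C@H](C)[C@H](O[Si](C)(C)C(C)(C)C)[C@H](C)[C@H]2[C@@H]1C#CC | intermediate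
17 | (1R,2S,3S,8R,8aR)-7-(2-methoxyprop-2-en-1-yl)-1,3,6-trimethyl-8-(prop-1-yn-1-yl)-1,2,3,4,8,8a-hexahydronaphthalen-2-ol | C=C(OC)CC1=C(C)C=C2C[C@H](C)[C@H](O)[C@H](C)[C@H]2[C@@H]1C#CC | intermediate
18 | (1R,3S,8R,8aR)-7-(2-methoxyprop-2-en-1-yl)-1,3,6-trimethyl-8-(prop-1-yn-1-yl)-3,4,8,8a-tetrahydronaphthalen-2(1H)-one | C=C(OC)CC1=C(C)C=C2C[C@H](C)C(=O)[C@H](C)[C@H]2[C@@H]1C#CC | intermediate
19 | (1R,3S,8S,8aR)-7-(2-methoxyprop-2-en-1-yl)-1,3,6-trimethyl-8-[(1Z)-2-(4,4,5,5-tetramethyl-1,3,2-dioxaborolan-2-yl)prop-1-en-1-yl]-3,4,8,8a-tetrahydronaphthalen-2(1H)-one | C=C(OC)CC1=C(C)C=C2C[C@H](C)C(=O)[C@H](C)[C@H]2[C@@H]1/C=C(\C)B3OC(C)(C)C(C)(C)O3 | intermediate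
20 | 1-[(tert-butyldimethylsilyl)oxy]propan-2-one | CC(=O)CO[Si](C)(C)C(C)(C)C | starting material
21 | triethyl phosphonoacetate | CCOC(=O)CP(=O)(OCC)OCC | starting material
22 | ethyl (2E)-4-[(tert-butyldimethylsilyl)oxy]-3-methylbut-2-enoate | CCOC(=O)/C=C(\C)CO[Si](C)(C)C(C)(C)C | intermediate
23 | (2E)-4-[(tert-butyldimethylsilyl)oxy]-3-methylbut-2-en-1-ol | OC/C=C(\C)CO[Si](C)(C)C(C)(C)C | intermediate
24 | (2E)-4-[(tert-butyldimethylsilyl)oxy]-3-methylbut-2-en-1-yl diethyl phosphate | CCOP(=O)(OCC)OC/C=C(\C)CO[Si](C)(C)C(C)(C)C | intermediate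
25 | (1R,3S,8S,8aR)-8-[(1E,3S)-3-({[tert-butyl(dimethyl)silyl]oxy}methyl)-2,3-dimethylpenta-1,4-dien-1-yl]-7-(2-methoxyprop-2-en-1-yl)-1,3,6-trimethyl-3,4,8,8a-tetrahydronaphthalen-2(1H)-one | C=C(OC)CC1=C(C)C=C2C[C@H](C)C(=O)[C@H](C)[C@H]2[C@@H]1/C=C(\C)[C@](C)(C=C)CO[Si](C)(C)C(C)(C)C | intermediate
26 | (1R,3S,8S,8aR)-8-[(1E,3S)-3-(hydroxymethyl)-2,3-dimethylpenta-1,4-dien-1-yl]-1,3,6-trimethyl-7-(2-oxopropyl)-3,4,8,8a-tetrahydronaphthalen-2(1H)-one | CC(=O)CC1=C(C)C=C2C[C@H](C)C(=O)[C@H](C)[C@H]2[C@@H]1/C=C(\C)[C@](C)(C=C)CO | intermediate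
27 | acrylic acid | C=CC(=O)O | starting material
28 | (2E,4S,5E)-4-(hydroxymethyl)-4,5-dimethyl-6-[(1S,6S,8R,8aR)-3,6,8-trimethyl-7-oxo-2-(2-oxopropyl)-1,5,6,7,8,8a-hexahydronaphthalen-1-yl]hexa-2,5-dienoic acid | CC(=O)CC1=C(C)C=C2C[C@H](C)C(=O)[C@H](C)[C@H]2[C@@H]1/C=C(\C)[C@](C)(/C=C/C(=O)O)CO | target

**Step count.** 19 steps in total. The longest linear sequence is 14 steps (steps 1, 2, 3, 4, 6, 8, 9, 10, 11, 12, 13, 17, 18, 19).

**Three steps most likely to fail**

1. Step 17. The catalyst may discriminate poorly between CH3 and CH2OSi at the γ-carbon, so that both configurations of the quaternary carbon form, or protodeboronation may outrun the coupling. The fallback replaces catalyst control by stereospecific 1,3-chirality transfer and sets out from 23 and 19. MnO2 oxidation of 23 would give (2E)-4-[(tert-butyldimethylsilyl)oxy]-3-methylbut-2-enal F1. Catalytic enantioselective methyl addition (Me2Zn, chiral amino alcohol ligand) would give (2S,3E)-5-[(tert-butyldimethylsilyl)oxy]-4-methylpent-3-en-2-ol F2, and phosphorylation would give the secondary phosphate (2S,3E)-5-[(tert-butyldimethylsilyl)oxy]-4-methylpent-3-en-2-yl diethyl phosphate F3. Copper-catalysed γ-selective anti-SN2′ coupling of F3 with 19 (achiral NHC–CuCl, NaOMe) would give the propenyl analogue of 25, F4, with the quaternary configuration dictated by the carbinol centre. Aqueous HF in MeCN would give the propenyl analogue of 26, F5. Cross-metathesis of F5 with 27 (propene lost) comes back to the route at 28.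

2. Step 6. Proton transfer to the enolisable enynone, 1,2- or 1,6-addition, or erosion of the syn selectivity may spoil the lithium enolate Michael addition. The fallback uses neutral enamine (Stork) annulation and sets out from 4. Condensation with (S)-2-(methoxymethyl)pyrrolidine (TsOH cat., Dean–Stark) would give the enamine (2S)-1-[(3R,4S,5S)-4-[(tert-butyldimethylsilyl)oxy]-3,5-dimethylcyclohex-1-en-1-yl]-2-(methoxymethyl)pyrrolidine F6. The matched pairing of the amine with the preference for attack anti to the adjacent methyl group should select the enantiotopic α-carbon. Michael addition to 8 (dioxane, rt → 60 °C) through the synclinal enamine transition state, then AcOH/NaOAc/H2O hydrolysis and cyclisation, comes back to the route at 11.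

3. Step 13. Borylcupration may place boron on the wrong alkyne carbon, or the diene or ketone may be borylated in competition. The fallback uses hydrozirconation, which puts the metal reliably at the less hindered alkyne carbon, and sets out from 17. Cp2Zr(H)Cl (2.2 equiv, THF), then I2, would give (1R,2S,3S,8R,8aR)-8-[(1E)-2-iodoprop-1-en-1-yl]-7-(2-methoxyprop-2-en-1-yl)-1,3,6-trimethyl-1,2,3,4,8,8a-hexahydronaphthalen-2-ol F7. Dess–Martin oxidation would give the ketone (1R,3S,8R,8aR)-8-[(1E)-2-iodoprop-1-en-1-yl]-7-(2-methoxyprop-2-en-1-yl)-1,3,6-trimethyl-3,4,8,8a-tetrahydronaphthalen-2(1H)-one F8. Miyaura borylation (B2pin2, PdCl2(PPh3)2, PPh3, KOPh, toluene, 50 °C) comes back to the route at 19.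

**Further compounds**

F1 | step 17 | (2E)-4-[(tert-butyldimethylsilyl)oxy]-3-methylbut-2-enal | O=C/C=C(\C)CO[Si](C)(C)C(C)(C)C
F2 | step 17 | (2S,3E)-5-[(tert-butyldimethylsilyl)oxy]-4-methylpent-3-en-2-ol | C[C@H](O)/C=C(\C)CO[Si](C)(C)C(C)(C)C
F3 | step 17 | (2S,3E)-5-[(tert-butyldimethylsilyl)oxy]-4-methylpent-3-en-2-yl diethyl phosphate | C[C@H](OP(=O)(OCC)OCC)/C=C(\C)CO[Si](C)(C)C(C)(C)C
F4 | step 17 | (1R,3S,8S,8aR)-8-[(1E,3S,4E)-3-({[tert-butyl(dimethyl)silyl]oxy}methyl)-2,3-dimethylhexa-1,4-dien-1-yl]-7-(2-methoxyprop-2-en-1-yl)-1,3,6-trimethyl-3,4,8,8a-tetrahydronaphthalen-2(1H)-one | C=C(OC)CC1=C(C)C=C2C[C@H](C)C(=O)[C@H](C)[C@H]2[C@@H]1/C=C(\C)[C@](C)(/C=C/C)CO[Si](C)(C)C(C)(C)C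
F5 | step 17 | (1R,3S,8S,8aR)-8-[(1E,3S,4E)-3-(hydroxymethyl)-2,3-dimethylhexa-1,4-dien-1-yl]-1,3,6-trimethyl-7-(2-oxopropyl)-3,4,8,8a-tetrahydronaphthalen-2(1H)-one | CC(=O)CC1=C(C)C=C2C[C@H](C)C(=O)[C@H](C)[C@H]2[C@@H]1/C=C(\C)[C@](C)(/C=C/C)CO
F6 | step 6 | (2S)-1-[(3R,4S,5S)-4-[(tert-butyldimethylsilyl)oxy]-3,5-dimethylcyclohex-1-en-1-yl]-2-(methoxymethyl)pyrrolidine | COC[C@@H]1CCCN1C1=C[C@@H](C)[C@@H](O[Si](C)(C)C(C)(C)C)[C@@H](C)C1
F7 | step 13 | (1R,2S,3S,8R,8aR)-8-[(1E)-2-iodoprop-1-en-1-yl]-7-(2-methoxyprop-2-en-1-yl)-1,3,6-trimethyl-1,2,3,4,8,8a-hexahydronaphthalen-2-ol | C=C(OC)CC1=C(C)C=C2C[C@H](C)[C@H](O)[C@H](C)[C@H]2[C@@H]1/C=C(\C)I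
F8 | step 13 | (1R,3S,8R,8aR)-8-[(1E)-2-iodoprop-1-en-1-yl]-7-(2-methoxyprop-2-en-1-yl)-1,3,6-trimethyl-3,4,8,8a-tetrahydronaphthalen-2(1H)-one | C=C(OC)CC1=C(C)C=C2C[C@H](C)C(=O)[C@H](C)[C@H]2[C@@H]1/C=C(\C)I
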